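The benzene ring (C3a–C7a) carries no stereocentre, so it is assembled last around the O1–C2–C3 unit, whose two stereocentres are taken from D-tartrate. The key step is a rhodium-catalysed intramolecular [4+2] cycloaddition of an ethynyl ether onto a tethered (E)-1,3-diene: it forms C3a–C7a and C6–C7, closing the dihydrofuran and the six-membered carbocycle in one operation, and DDQ then aromatises the cyclohexa-1,4-diene. The precursor is an acyclic dienyne in which O1 bears the ethynyl group, C3 a silyl ether, the diene's internal carbon the (R)-butynol-derived silyloxyethyl chain, and C2 a silyl-protected 2-hydroxyprop-2-yl group as a masked isopropenyl group.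

Key step: step 14

Remarks on the chemistry:
- Atom numbers O1, C2, C3, C3a–C7a are those of the 2,3-dihydrobenzofuran of the target and are used for the acyclic intermediates too. TBS = tert-butyldimethylsilyl.
- Correction of the precursor: an ethynyl ether on a carbon that also carries an isopropenyl group is an allyl alkynyl ether. That class rearranges by a [3,3] shift to a ketene far below room temperature. C2 therefore carries a 2-(silyloxy)prop-2-yl group until O1 has become an aryl ether; the isopropenyl group is released afterwards by dehydration.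
- The ethynyl ether is built from a formate ester and not from an alkoxide, because a metal alkoxide at O2 would set off migration of the neighbouring silyl groups.
- Assumption: 1 is bought as such; it is the acetonide of dimethyl D-tartrate.

Step 1
Reactants: 1 dimethyl (4S,5S)-2,2-dimethyl-1,3-dioxolane-4,5-dicarboxylate
Product: 2 methyl (4S,5R)-5-(hydroxymethyl)-2,2-dimethyl-1,3-dioxolane-4-carboxylate
Conditions: NaBH4 (0.6 equiv), MeOH, 0 °C
Reagents that add atoms: none
Why: Chemoselective borohydride reduction of an activated α-alkoxy ester with a limited amount of hydride should stop largely at the mono-alcohol, and because 1 is C2-symmetric either ester gives the same product with both stereocentres untouched.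

Step 2
Reactants: 2 methyl (4S,5R)-5-(hydroxymethyl)-2,2-dimethyl-1,3-dioxolane-4-carboxylate
Product: 3 2-[(4S,5R)-5-(hydroxymethyl)-2,2-dimethyl-1,3-dioxolan-4-yl]propan-2-ol
Conditions: MeMgBr (3.5 equiv), THF, 0 °C to rt; aq NH4Cl
Reagents that add atoms: methylmagnesium bromide, C[Mg]Br
Why: Double Grignard addition to the remaining ester should give the tertiary carbinol that serves as the masked isopropenyl group, the first equivalent being spent on the free hydroxyl and the trans-dioxolane keeping both stereocentres fixed.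

Step 3
Reactants: 3 2-[(4S,5R)-5-(hydroxymethyl)-2,2-dimethyl-1,3-dioxolan-4-yl]propan-2-ol
Product: 4 (4S,5S)-5-(2-hydroxypropan-2-yl)-2,2-dimethyl-1,3-dioxolane-4-carbaldehyde
Conditions: Dess–Martin periodinane, NaHCO3, CH2Cl2, 0 °C to rt
Reagents that add atoms: none
Why: Dess–Martin oxidation converts the primary alcohol into the aldehyde under buffered conditions that do not epimerise the α-alkoxy centre, leaves the tertiary alcohol alone, and the trans ring fusion disfavours lactol formation.

Step 4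
Reactants: 4 (4S,5S)-5-(2-hydroxypropan-2-yl)-2,2-dimethyl-1,3-dioxolane-4-carbaldehyde
Product: 5 2-[(4S,5R)-5-[(E)-2-iodoethenyl]-2,2-dimethyl-1,3-dioxolan-4-yl]propan-2-ol
Conditions: CrCl2 (6 equiv), CHI3 (2 equiv), THF–dioxane, 0 °C to rt
Reagents that add atoms: iodoform, IC(I)I
Why: Takai olefination of the α-alkoxy aldehyde should give the (E)-iodoalkene selectively through anti elimination from the gem-dichromium adduct, and the divalent chromium reagent tolerates the free tertiary hydroxyl.

Step 5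
Reactants: 5 2-[(4S,5R)-5-[(E)-2-iodoethenyl]-2,2-dimethyl-1,3-dioxolan-4-yl]propan-2-ol
Product: 6 tert-butyl({2-[(4S,5R)-5-[(E)-2-iodoethenyl]-2,2-dimethyl-1,3-dioxolan-4-yl]propan-2-yl}oxy)dimethylsilane
Conditions: TBSOTf, 2,6-lutidine, CH2Cl2, 0 °C to rt
Reagents that add atoms: tert-butyldimethylsilyl trifluoromethanesulfonate, CC(C)(C)[Si](C)(C)OS(=O)(=O)C(F)(F)F
Why: Silyl triflate silylation protects a tertiary alcohol cleanly, and it is done while O2 and O3 are still tied up in the acetonide so that only the tertiary oxygen can react.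

Step 6
Reactants: 6 tert-butyl({2-[(4S,5R)-5-[(E)-2-iodoethenyl]-2,2-dimethyl-1,3-dioxolan-4-yl]propan-2-yl}oxy)dimethylsilane
Product: 7 (1E,3R,4S)-5-[(tert-butyldimethylsilyl)oxy]-1-iodo-5-methylhex-1-ene-3,4-diol
Conditions: AcOH–H2O (4:1), 50 °C
Reagents that add atoms: none
Why: Acid-catalysed acetal hydrolysis removes the isopropylidene group, while the hindered tertiary silyl ether and the iodoalkene should be stable to warm aqueous acetic acid.

Step 7
Reactants: 7 (1E,3R,4S)-5-[(tert-butyldimethylsilyl)oxy]-1-iodo-5-methylhex-1-ene-3,4-diol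
Product: 8 (1E,3R,4S)-3,5-bis[(tert-butyldimethylsilyl)oxy]-1-iodo-5-methylhex-1-en-4-ol
Conditions: TBSCl (1.1 equiv), imidazole, DMF, 0 °C to rt
Reagents that add atoms: tert-butyldimethylsilyl chloride, CC(C)(C)[Si](C)(C)Cl
Why: Sterically controlled monosilylation should take place at O3, an allylic secondary hydroxyl, because O2 is neopentyl-like next to the quaternary silyloxy carbon.

Step 8
Reactants: 8 (1E,3R,4S)-3,5-bis[(tert-butyldimethylsilyl)oxy]-1-iodo-5-methylhex-1-en-4-ol
Product: 9 (1E,3R,4S)-3,5-bis[(tert-butyldimethylsilyl)oxy]-1-iodo-5-methylhex-1-en-4-yl formate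
Conditions: acetic formic anhydride, pyridine, DMAP (cat.), CH2Cl2, 0 °C to rt
Reagents that add atoms: acetic formic anhydride, CC(=O)OC=O
Why: Formylation by acyl transfer from the mixed anhydride esterifies the hindered hydroxyl without forming an alkoxide, so no silyl group can migrate onto O2, and the small formyl group is the handle for the alkynyl ether.

Step 9
Reactants: 9 (1E,3R,4S)-3,5-bis[(tert-butyldimethylsilyl)oxy]-1-iodo-5-methylhex-1-en-4-yl formate
Product: 10 (1E,3R,4S)-3,5-bis[(tert-butyldimethylsilyl)oxy]-4-[(2,2-dichloroethenyl)oxy]-1-iodo-5-methylhex-1-ene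
Conditions: PPh3 (4 equiv), CCl4 (10 equiv), THF, 60 °C
Reagents that add atoms: tetrachloromethane, ClC(Cl)(Cl)Cl
Why: Wittig-type dichloromethylenation of a formate ester with Ph3P=CCl2 made in the flask is a known route to 2,2-dichlorovinyl ethers under neutral conditions that silyl ethers and iodoalkenes tolerate.

Step 10
Reactants: 11 (R)-but-3-yn-2-ol
Product: 12 (R)-tert-butyl(but-3-yn-2-yloxy)dimethylsilane
Conditions: TBSCl, imidazole, CH2Cl2, 0 °C to rt
Reagents that add atoms: tert-butyldimethylsilyl chloride, CC(C)(C)[Si](C)(C)Cl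
Why: Standard silylation of the secondary propargylic alcohol, in which the stereocentre takes no part.

Step 11
Reactants: 12 (R)-tert-butyl(but-3-yn-2-yloxy)dimethylsilane
Product: 13 (R)-tert-butyldimethyl{[3-(tributylstannyl)but-3-en-2-yl]oxy}silane
Conditions: Bu3SnH (1.5 equiv), Mo(CO)3(CNtBu)3 (2 mol %), hydroquinone (cat.), THF, 55 °C
Reagents that add atoms: tributyltin hydride, CCCC[SnH](CCCC)CCCC
Why: Molybdenum-catalysed hydrostannation of propargylic ethers is known to place tin on the internal carbon, which gives the 1,1-disubstituted alkenylstannane needed for the branched diene and leaves the carbinol centre untouched.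

Step 12
Reactants: 10 (1E,3R,4S)-3,5-bis[(tert-butyldimethylsilyl)oxy]-4-[(2,2-dichloroethenyl)oxy]-1-iodo-5-methylhex-1-ene; 13 (R)-tert-butyldimethyl{[3-(tributylstannyl)but-3-en-2-yl]oxy}silane
Product: 14 (2R,4E,6R,7S)-2,6,8-tris[(tert-butyldimethylsilyl)oxy]-7-[(2,2-dichloroethenyl)oxy]-8-methyl-3-methylidenenon-4-ene
Conditions: Pd(PPh3)4 (5 mol %), CuI (10 mol %), CsF (2 equiv), DMF, 45 °C
Reagents that add atoms: none
Why: Stille coupling under copper and fluoride co-promotion, conditions suited to hindered 1-substituted alkenylstannanes, proceeds with retention of the (E)-iodoalkene geometry, and zerovalent palladium inserts into the C–I bond far faster than into the C–Cl bonds of the dichlorovinyl ether.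

Step 13
Reactants: 14 (2R,4E,6R,7S)-2,6,8-tris[(tert-butyldimethylsilyl)oxy]-7-[(2,2-dichloroethenyl)oxy]-8-methyl-3-methylidenenon-4-ene
Product: 16 (2R,4E,6R,7S)-2,6,8-tris[(tert-butyldimethylsilyl)oxy]-7-(ethynyloxy)-8-methyl-3-methylidenenon-4-ene, via lithium acetylide 15 (not isolated)
Conditions: n-BuLi (2.3 equiv), THF, −78 °C; MeOH, −78 °C; cold work-up
Reagents that add atoms: none
Why: Dehydrochlorination then chlorine–lithium exchange of a 2,2-dichlorovinyl ether with two equivalents of n-BuLi is the known route to lithium alkynyl ethers, and cold protonation should give an ethynyl ether that can be handled because C2 is not allylic.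

Step 14
Reactants: 16 (2R,4E,6R,7S)-2,6,8-tris[(tert-butyldimethylsilyl)oxy]-7-(ethynyloxy)-8-methyl-3-methylidenenon-4-ene
Product: 18 (2S,3R)-3-[(tert-butyldimethylsilyl)oxy]-5-{(1R)-1-[(tert-butyldimethylsilyl)oxy]ethyl}-2-{2-[(tert-butyldimethylsilyl)oxy]propan-2-yl}-2,3-dihydro-1-benzofuran (2,3-cis), via cyclohexa-1,4-diene cycloadduct 17 (not isolated)
Conditions: [RhCl(C8H14)2]2 (5 mol %), P[OCH(CF3)2]3 (20 mol %), THF, rt; then DDQ (1.2 equiv), 0 °C
Reagents that add atoms: none
Why: Proposed new method: the monovalent rhodium centre should bind the alkyne and the diene, couple C7a with C3a by oxidative cyclisation to an allyl-rhodacycle and then form C6–C7 by reductive elimination, giving the cyclohexa-1,4-diene 17, and DDQ then takes one hydrogen each from C3a and C6, both doubly allylic, to aromatise the ring. The closest known reactions are the rhodium-catalysed intramolecular [4+2] cycloadditions of ether-tethered dienynes and of ynamide-tethered dienes, the latter followed by DDQ aromatisation to indolines; an alkynyl ether has not been shown as the two-carbon partner, but it is electronically close to an ynamide and alkynyl ethers are known partners in rhodium-catalysed [2+2+2] cycloadditions. The five-membered O1–C2–C3–C3a–C7a ring closes in the oxidative cyclisation with the three-atom tether inside the ring (fused, exo-type closure), and the six-membered carbocycle closes in the reductive elimination. No stereocentre is kept from this step, since the C3a centre of 17 is erased by DDQ, and C2, C3 and the carbinol centre are spectators, so the cis relation comes unchanged from the threo diol of the tartrate. Because the alkyne is held by the tether, its oxygen-bearing carbon can only reach the near diene terminus, which places the butynol-derived chain at C5, para to O1; the (E)-alkene from step 4 lets the diene reach the alkyne, and a neutral catalyst at room temperature should let cyclisation outrun retro-ene loss of ketene, the [3,3] shift being closed because C2 is not allylic.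

Step 15
Reactants: 18 (2S,3R)-3-[(tert-butyldimethylsilyl)oxy]-5-{(1R)-1-[(tert-butyldimethylsilyl)oxy]ethyl}-2-{2-[(tert-butyldimethylsilyl)oxy]propan-2-yl}-2,3-dihydro-1-benzofuran
Product: 19 (2S,3R)-5-[(1R)-1-hydroxyethyl]-2-(2-hydroxypropan-2-yl)-2,3-dihydro-1-benzofuran-3-ol
Conditions: TBAF (6 equiv), THF, rt to 45 °C
Reagents that add atoms: none
Why: Fluoride-induced desilylation should cleave all three silyl ethers (the tertiary one on gentle warming) without acid, which avoids ionisation of the benzylic C3–O bond and elimination to the benzofuran.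

Step 16
Reactants: 19 (2S,3R)-5-[(1R)-1-hydroxyethyl]-2-(2-hydroxypropan-2-yl)-2,3-dihydro-1-benzofuran-3-ol; 20 3-methylbutanoic anhydride (isovaleric anhydride)
Product: 21 (1R)-1-[(2S,3R)-2-(2-hydroxypropan-2-yl)-3-(3-methylbutanoyloxy)-2,3-dihydro-1-benzofuran-5-yl]ethyl 3-methylbutanoate
Conditions: 20 (2.5 equiv), DMAP (0.2 equiv), Et3N, CH2Cl2, 0 °C to rt
Reagents that add atoms: none
Why: DMAP-catalysed acylation with the anhydride (nucleophilic acyl-transfer catalysis) should esterify the two secondary benzylic hydroxyls, while the tertiary hydroxyl is too hindered to react under these conditions.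

Step 17
Reactants: 21 (1R)-1-[(2S,3R)-2-(2-hydroxypropan-2-yl)-3-(3-methylbutanoyloxy)-2,3-dihydro-1-benzofuran-5-yl]ethyl 3-methylbutanoate
Product: 22 (1R)-1-[(2R,3R)-3-(3-methylbutanoyloxy)-2-(prop-1-en-2-yl)-2,3-dihydro-1-benzofuran-5-yl]ethyl 3-methylbutanoate
Conditions: Burgess reagent, toluene, 50 °C
Reagents that add atoms: none
Why: Burgess dehydration of the tertiary alcohol proceeds by syn elimination through the sulfamate ester and should take one of six methyl hydrogens in preference to the single, inductively deactivated hydrogen on C2, giving the isopropenyl group without acid or base that could eliminate the C3 ester.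

Step 18
Reactants: 22 (1R)-1-[(2R,3R)-3-(3-methylbutanoyloxy)-2-(prop-1-en-2-yl)-2,3-dihydro-1-benzofuran-5-yl]ethyl 3-methylbutanoate
Product: 23 (1R)-1-[(2R,3R)-2-(3-hydroxyprop-1-en-2-yl)-3-(3-methylbutanoyloxy)-2,3-dihydro-1-benzofuran-5-yl]ethyl 3-methylbutanoate
Conditions: SeO2 (0.5 equiv), t-BuOOH (3 equiv), CH2Cl2, rt
Reagents that add atoms: SeO2, O=[Se]=O (transfers the oxygen; reoxidised by tert-butyl hydroperoxide, CC(C)(C)OO)
Why: Riley allylic oxidation (ene reaction then [2,3]-sigmatropic shift) of a 1,1-disubstituted alkene should attack the methyl group in preference to the oxygen-bearing methine at C2, as is known for isopropenyl-dihydrobenzofurans.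

Step 19
Reactants: 23 (1R)-1-[(2R,3R)-2-(3-hydroxyprop-1-en-2-yl)-3-(3-methylbutanoyloxy)-2,3-dihydro-1-benzofuran-5-yl]ethyl 3-methylbutanoate
Product: 24 (1R)-1-[(2R,3R)-3-(3-methylbutanoyloxy)-2-(3-oxoprop-1-en-2-yl)-2,3-dihydro-1-benzofuran-5-yl]ethyl 3-methylbutanoate (CNP0316116.1)
Conditions: MnO2 (activated, 15 equiv), CH2Cl2, rt
Reagents that add atoms: none
Why: Chemoselective MnO2 oxidation converts the allylic alcohol, and any of it already oxidised further in step 18 is the same product, into the α-substituted acrolein under neutral conditions that do not endanger the C2 hydrogen or the C3 ester.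

Compound list
1 | dimethyl (4S,5S)-2,2-dimethyl-1,3-dioxolane-4,5-dicarboxylate (dimethyl 2,3-O-isopropylidene-D-tartrate) | COC(=O)[C@H]1OC(C)(C)O[C@@H]1C(=O)OC | starting material
2 | methyl (4S,5R)-5-(hydroxymethyl)-2,2-dimethyl-1,3-dioxolane-4-carboxylate | COC(=O)[C@H]1OC(C)(C)O[C@@H]1CO | intermediate
3 | 2-[(4S,5R)-5-(hydroxymethyl)-2,2-dimethyl-1,3-dioxolan-4-yl]propan-2-ol | CC(C)(O)[C@H]1OC(C)(C)O[C@@H]1CO | intermediate
4 | (4S,5S)-5-(2-hydroxypropan-2-yl)-2,2-dimethyl-1,3-dioxolane-4-carbaldehyde | CC(C)(O)[C@H]1OC(C)(C)O[C@@H]1C=O | intermediate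
5 | 2-[(4S,5R)-5-[(E)-2-iodoethenyl]-2,2-dimethyl-1,3-dioxolan-4-yl]propan-2-ol | CC(C)(O)[C@H]1OC(C)(C)O[C@@H]1/C=C/I | intermediate
6 | tert-butyl({2-[(4S,5R)-5-[(E)-2-iodoethenyl]-2,2-dimethyl-1,3-dioxolan-4-yl]propan-2-yl}oxy)dimethylsilane | CC(C)(O[Si](C)(C)C(C)(C)C)[C@H]1OC(C)(C)O[C@@H]1/C=C/I | intermediate
7 | (1E,3R,4S)-5-[(tert-butyldimethylsilyl)oxy]-1-iodo-5-methylhex-1-ene-3,4-diol | CC(C)(O[Si](C)(C)C(C)(C)C)[C@@H](O)[C@H](O)/C=C/I | intermediate
8 | (1E,3R,4S)-3,5-bis[(tert-butyldimethylsilyl)oxy]-1-iodo-5-methylhex-1-en-4-ol | CC(C)(O[Si](C)(C)C(C)(C)C)[C@@H](O)[C@H](O[Si](C)(C)C(C)(C)C)/C=C/I | intermediate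
9 | (1E,3R,4S)-3,5-bis[(tert-butyldimethylsilyl)oxy]-1-iodo-5-methylhex-1-en-4-yl formate | CC(C)(O[Si](C)(C)C(C)(C)C)[C@@H](OC=O)[C@H](O[Si](C)(C)C(C)(C)C)/C=C/I | intermediate
10 | (1E,3R,4S)-3,5-bis[(tert-butyldimethylsilyl)oxy]-4-[(2,2-dichloroethenyl)oxy]-1-iodo-5-methylhex-1-ene | CC(C)(O[Si](C)(C)C(C)(C)C)[C@@H](OC=C(Cl)Cl)[C@H](O[Si](C)(C)C(C)(C)C)/C=C/I | intermediate
11 | (R)-but-3-yn-2-ol | C#C[C@@H](C)O | starting material
12 | (R)-tert-butyl(but-3-yn-2-yloxy)dimethylsilane | C#C[C@@H](C)O[Si](C)(C)C(C)(C)C | intermediate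
13 | (R)-tert-butyldimethyl{[3-(tributylstannyl)but-3-en-2-yl]oxy}silane | C=C([Sn](CCCC)(CCCC)CCCC)[C@@H](C)O[Si](C)(C)C(C)(C)C | intermediate
14 | (2R,4E,6R,7S)-2,6,8-tris[(tert-butyldimethylsilyl)oxy]-7-[(2,2-dichloroethenyl)oxy]-8-methyl-3-methylidenenon-4-ene | CC(C)(O[Si](C)(C)C(C)(C)C)[C@@H](OC=C(Cl)Cl)[C@H](O[Si](C)(C)C(C)(C)C)/C=C/C(=C)[C@@H](C)O[Si](C)(C)C(C)(C)C | intermediate
15 | lithium acetylide of 16 (lithium on the terminal alkyne carbon; not isolated) | CC(C)(O[Si](C)(C)C(C)(C)C)[C@@H](OC#C[Li])[C@H](O[Si](C)(C)C(C)(C)C)/C=C/C(=C)[C@@H](C)O[Si](C)(C)C(C)(C)C | intermediate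
16 | (2R,4E,6R,7S)-2,6,8-tris[(tert-butyldimethylsilyl)oxy]-7-(ethynyloxy)-8-methyl-3-methylidenenon-4-ene (key-step precursor) | CC(C)(O[Si](C)(C)C(C)(C)C)[C@@H](OC#C)[C@H](O[Si](C)(C)C(C)(C)C)/C=C/C(=C)[C@@H](C)O[Si](C)(C)C(C)(C)C | intermediate
17 | (2S,3R)-3-[(tert-butyldimethylsilyl)oxy]-5-{(1R)-1-[(tert-butyldimethylsilyl)oxy]ethyl}-2-{2-[(tert-butyldimethylsilyl)oxy]propan-2-yl}-2,3,3a,6-tetrahydro-1-benzofuran (C3a epimer not defined; not isolated) | CC(C)(O[Si](C)(C)C(C)(C)C)[C@H]1OC2=CCC([C@@H](C)O[Si](C)(C)C(C)(C)C)=CC2[C@H]1O[Si](C)(C)C(C)(C)C | intermediate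
18 | (2S,3R)-3-[(tert-butyldimethylsilyl)oxy]-5-{(1R)-1-[(tert-butyldimethylsilyl)oxy]ethyl}-2-{2-[(tert-butyldimethylsilyl)oxy]propan-2-yl}-2,3-dihydro-1-benzofuran (2,3-cis; key-step product) | CC(C)(O[Si](C)(C)C(C)(C)C)[C@H]1Oc2ccc([C@@H](C)O[Si](C)(C)C(C)(C)C)cc2[C@H]1O[Si](C)(C)C(C)(C)C | intermediate
19 | (2S,3R)-5-[(1R)-1-hydroxyethyl]-2-(2-hydroxypropan-2-yl)-2,3-dihydro-1-benzofuran-3-ol | CC(C)(O)[C@H]1Oc2ccc([C@@H](C)O)cc2[C@H]1O | intermediate
20 | 3-methylbutanoic anhydride (isovaleric anhydride) | CC(C)CC(=O)OC(=O)CC(C)C | starting material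
21 | (1R)-1-[(2S,3R)-2-(2-hydroxypropan-2-yl)-3-(3-methylbutanoyloxy)-2,3-dihydro-1-benzofuran-5-yl]ethyl 3-methylbutanoate | CC(C)(O)[C@H]1Oc2ccc([C@@H](C)OC(=O)CC(C)C)cc2[C@H]1OC(=O)CC(C)C | intermediate
22 | (1R)-1-[(2R,3R)-3-(3-methylbutanoyloxy)-2-(prop-1-en-2-yl)-2,3-dihydro-1-benzofuran-5-yl]ethyl 3-methylbutanoate | C=C(C)[C@H]1Oc2ccc([C@@H](C)OC(=O)CC(C)C)cc2[C@H]1OC(=O)CC(C)C | intermediate
23 | (1R)-1-[(2R,3R)-2-(3-hydroxyprop-1-en-2-yl)-3-(3-methylbutanoyloxy)-2,3-dihydro-1-benzofuran-5-yl]ethyl 3-methylbutanoate | C=C(CO)[C@H]1Oc2ccc([C@@H](C)OC(=O)CC(C)C)cc2[C@H]1OC(=O)CC(C)C | intermediate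
24 | (1R)-1-[(2R,3R)-3-(3-methylbutanoyloxy)-2-(3-oxoprop-1-en-2-yl)-2,3-dihydro-1-benzofuran-5-yl]ethyl 3-methylbutanoate (CNP0316116.1) | C=C(C=O)[C@H]1Oc2ccc([C@@H](C)OC(=O)CC(C)C)cc2[C@H]1OC(=O)CC(C)C | target

Total step count: 19.
Longest linear sequence: 17 steps (steps 1–9 and 12–19, from 1 to 24); steps 10 and 11 make the stannane 13.

Steps most likely to fail

1. Step 14 (the step labelled as a proposed new method). The ethynyl ether may be used up before oxidative cyclisation with the diene, by retro-ene fragmentation to a ketene, by rhodium vinylidene formation at the terminal alkyne, or by oligomerisation. The fallback builds the two rings one after the other with known reaction types; it sets out from 10 and comes back at 19.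
   - Excess n-BuLi (THF, −78 °C, then MeOH) performs iodine–lithium exchange at the iodoalkene and converts the dichlorovinyl ether into the alkynyl ether in the same flask. Protonation should give the 1,6-enyne (3R,4S)-3,5-bis[(tert-butyldimethylsilyl)oxy]-4-(ethynyloxy)-5-methylhex-1-ene F1.
   - Ring-closing enyne metathesis with the second-generation Grubbs catalyst under ethylene (CH2Cl2, 40 °C), a reaction known for alkynyl ethers, closes the O1–C2–C3–C3a–C7a ring as the 5-ethenyl-2,3-dihydrofuran F2.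
   - This 2-alkoxy-1,3-diene should undergo a Diels–Alder reaction with but-3-yn-2-one (toluene, rt to 60 °C), the alkoxy group directing the acetyl group para to C7a, to give the cyclohexa-1,4-diene adduct F3. DDQ aromatises it in the same flask to the 5-acetyl-2,3-dihydrobenzofuran F4.
   - Corey–Bakshi–Shibata reduction with the (S)-2-methyl-oxazaborolidine and BH3·SMe2 (THF, −20 °C) sets the (R)-carbinol, giving the alcohol F5. TBAF as in step 15 then gives triol 19.

2. Step 9. Addition of the phosphorus ylide to a formate shielded on both sides may be slow, so that silyl ether cleavage by the chlorophosphonium by-product takes over on prolonged heating. The fallback is the classical route to alkoxyacetylenes through a bromovinyl ether; it sets out from 9 and comes back at 16.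
   - Methylenation of the formate with Cp2TiMe2 (toluene, 65 °C) gives the vinyl ether F6.
   - Br2 (CH2Cl2, −78 °C) adds to the enol ether much faster than to the iodoalkene, giving the 1,2-dibromoethyl ether F7. DBU converts it in the same flask into the (Z)-2-bromovinyl ether F8.
   - Coupling with 13 under the conditions of step 12, the C–I bond reacting before the electron-rich C–Br bond, gives the diene F9.
   - LDA (2.2 equiv, THF, −78 °C, then MeOH) effects anti dehydrobromination and gives 16.

3. Step 12. Tin-to-palladium transfer at the 1,1-disubstituted alkenylstannane may be slow, so that protodestannylation, homocoupling or cine substitution compete. The fallback replaces tin by zinc; it sets out from 13 and comes back at 14.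
   - Iododestannylation (I2, CH2Cl2, 0 °C) gives (R)-tert-butyl[(3-iodobut-3-en-2-yl)oxy]dimethylsilane F10.
   - t-BuLi (2 equiv, Et2O, −78 °C) and then ZnCl2 give the alkenylzinc chloride F11, which is used at once.
   - Negishi coupling of F11 with 10 (Pd(PPh3)4, THF, rt), in which transmetalation from zinc is fast even at a 1,1-disubstituted alkenyl carbon, gives 14.

Further compounds
F1 | step 14 | (3R,4S)-3,5-bis[(tert-butyldimethylsilyl)oxy]-4-(ethynyloxy)-5-methylhex-1-ene | CC(C)(O[Si](C)(C)C(C)(C)C)[C@@H](OC#C)[C@H](O[Si](C)(C)C(C)(C)C)C=C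
F2 | step 14 | (2S,3R)-3-[(tert-butyldimethylsilyl)oxy]-2-{2-[(tert-butyldimethylsilyl)oxy]propan-2-yl}-5-ethenyl-2,3-dihydrofuran | CC(C)(O[Si](C)(C)C(C)(C)C)[C@H]1OC(C=C)=C[C@H]1O[Si](C)(C)C(C)(C)C
F3 | step 14 | 1-[(2S,3R)-3-[(tert-butyldimethylsilyl)oxy]-2-{2-[(tert-butyldimethylsilyl)oxy]propan-2-yl}-2,3,3a,6-tetrahydro-1-benzofuran-5-yl]ethan-1-one (C3a epimer not defined) | CC(C)(O[Si](C)(C)C(C)(C)C)[C@H]1OC2=CCC(C(C)=O)=CC2[C@H]1O[Si](C)(C)C(C)(C)C
F4 | step 14 | 1-[(2S,3R)-3-[(tert-butyldimethylsilyl)oxy]-2-{2-[(tert-butyldimethylsilyl)oxy]propan-2-yl}-2,3-dihydro-1-benzofuran-5-yl]ethan-1-one | CC(C)(O[Si](C)(C)C(C)(C)C)[C@H]1Oc2ccc(C(C)=O)cc2[C@H]1O[Si](C)(C)C(C)(C)C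
F5 | step 14 | (1R)-1-[(2S,3R)-3-[(tert-butyldimethylsilyl)oxy]-2-{2-[(tert-butyldimethylsilyl)oxy]propan-2-yl}-2,3-dihydro-1-benzofuran-5-yl]ethan-1-ol | CC(C)(O[Si](C)(C)C(C)(C)C)[C@H]1Oc2ccc([C@@H](C)O)cc2[C@H]1O[Si](C)(C)C(C)(C)C
F6 | step 9 | (1E,3R,4S)-3,5-bis[(tert-butyldimethylsilyl)oxy]-4-(ethenyloxy)-1-iodo-5-methylhex-1-ene | CC(C)(O[Si](C)(C)C(C)(C)C)[C@@H](OC=C)[C@H](O[Si](C)(C)C(C)(C)C)/C=C/I
F7 | step 9 | (1E,3R,4S)-3,5-bis[(tert-butyldimethylsilyl)oxy]-4-(1,2-dibromoethoxy)-1-iodo-5-methylhex-1-ene (bromo-acetal centre not defined) | CC(C)(O[Si](C)(C)C(C)(C)C)[C@@H](OC(Br)CBr)[C@H](O[Si](C)(C)C(C)(C)C)/C=C/I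
F8 | step 9 | (1E,3R,4S)-4-{[(Z)-2-bromoethenyl]oxy}-3,5-bis[(tert-butyldimethylsilyl)oxy]-1-iodo-5-methylhex-1-ene | CC(C)(O[Si](C)(C)C(C)(C)C)[C@@H](O/C=C\Br)[C@H](O[Si](C)(C)C(C)(C)C)/C=C/I
F9 | step 9 | (2R,4E,6R,7S)-7-{[(Z)-2-bromoethenyl]oxy}-2,6,8-tris[(tert-butyldimethylsilyl)oxy]-8-methyl-3-methylidenenon-4-ene | CC(C)(O[Si](C)(C)C(C)(C)C)[C@@H](O/C=C\Br)[C@H](O[Si](C)(C)C(C)(C)C)/C=C/C(=C)[C@@H](C)O[Si](C)(C)C(C)(C)C
F10 | step 12 | (R)-tert-butyl[(3-iodobut-3-en-2-yl)oxy]dimethylsilane | C=C(I)[C@@H](C)O[Si](C)(C)C(C)(C)C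
F11 | step 12 | {(3R)-3-[(tert-butyldimethylsilyl)oxy]but-1-en-2-yl}zinc chloride | C=C([Zn]Cl)[C@@H](C)O[Si](C)(C)C(C)(C)C
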